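**Retrosynthetic overview**

1. Target ⇒ last step closes ring A (left oxepane) and ring B (methylidene-cyclohexane) together on an acyclic diepoxide already tethered to the finished right half. An epoxide-to-epoxide oxonium relay is ended by a 2-(silylmethyl)alkene, which gives the exocyclic C10 methylene and the only free hydroxyl (C3).
2. C11–C12 bond ⇒ B-alkyl Suzuki coupling of the right-half vinyl group (after hydroboration) with a left-half (Z)-iodoalkene/allylsilane diepoxide made from geranyl bromide.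
3. Right half ⇒ ring D (oxepane) and ring C (cyclohexane) closed together by the same type of cascade, ended 6-exo by an allylsilane that leaves the C14 vinyl handle.
4. C15 (tertiary acetate) comes from (3S,6E)-nerolidol; the other oxygenated stereocentres come from Shi epoxidation; C14 and C11 come from chair transition states.
5. Ring order: D + C in one operation (step 4), then A + B in one operation (step 10).

Conventions: locants follow the squalene-type chain (left half C2–C11, linker C12–C13, right half C14–C23); the target is read as 3R,6R,7R,11S,14R,15S,18R,19R,22R in this numbering.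
Assumption: natural (+)-(3S,6E)-nerolidol (e.g. from cabreuva oil) is bought as the single enantiomer.

**Route**

Step 1
Reactants: 1 (3S,6E)-nerolidol
Product: 2 (3S,6E)-nerolidyl acetate
Conditions: Ac2O, Et3N, DMAP (cat.), CH2Cl2, rt
Reagents that add atoms: acetic anhydride, CC(=O)OC(C)=O
Why: DMAP-catalysed acyl transfer to the tertiary allylic alcohol under basic conditions installs the C15 acetate of the target at the outset without breaking the C–O bond (configuration kept) and stops the hydroxyl from attacking the epoxides made next.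

Step 2
Reactants: 2 (3S,6E)-nerolidyl acetate
Product: 3 (3S,6R,7R,10R)-6,7:10,11-diepoxy-3,7,11-trimethyldodec-1-en-3-yl acetate
Conditions: D-fructose-derived Shi ketone (1,2:4,5-di-O-isopropylidene-β-D-erythro-hexo-2,3-diulo-2,6-pyranose, 0.5 equiv), KHSO5 (as 2KHSO5·KHSO4·K2SO4), K2CO3, Bu4NHSO4, MeCN/CH2(OMe)2/aq. Na2B4O7–Na2EDTA buffer, 0 °C
Reagents that add atoms: potassium peroxymonosulfate, [K+].[O-]S(=O)(=O)OO
Why: Shi asymmetric epoxidation, in which the chiral dioxirane attacks the two electron-rich trisubstituted alkenes through a spiro transition state to give the (6R,7R) and (10R) epoxides, while the vinyl group next to the quaternary acetoxy carbon is inert.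

Step 3
Reactants: 3 (3S,6R,7R,10R)-6,7:10,11-diepoxy-3,7,11-trimethyldodec-1-en-3-yl acetate; 4 allyltrimethylsilane
Product: 5 (2E,4S,7R,8R,11R)-7,8:11,12-diepoxy-4,8,12-trimethyl-1-(trimethylsilyl)tridec-2-en-4-yl acetate
Conditions: 4 (4 equiv), second-generation Hoveyda–Grubbs catalyst RuCl2(H2IMes)(=CH–C6H4-2-OiPr) (5 mol %), CH2Cl2, 40 °C
Reagents that add atoms: none
Why: Olefin cross-metathesis between the hindered vinyl group (which cannot homodimerise) and excess allylsilane, driven by loss of ethene, gives mainly the E-allylsilane; the E/Z ratio does not matter because this alkene carbon becomes an unsubstituted vinyl carbon in step 4.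

Step 4
Reactants: 5 (2E,4S,7R,8R,11R)-7,8:11,12-diepoxy-4,8,12-trimethyl-1-(trimethylsilyl)tridec-2-en-4-yl acetate
Product: 7 (3R,5aR,6R,7S,9aR)-6-ethenyl-3-hydroxy-2,2,5a,7-tetramethyldecahydro-1-benzoxepin-7-yl acetate, via trimethylsilyl ether 6 (not isolated)
Conditions: TMSOTf (0.3 equiv), 2,6-di-tert-butyl-4-methylpyridine (0.5 equiv), CH2Cl2, −78 °C; then 1 M aq. HCl, THF, 0 °C
Reagents that add atoms: none
Why: Lewis-acid-promoted epoxide-opening oxa-/carbacyclisation cascade with Sakurai-type allylsilane termination, in which the silylated terminal epoxide is opened at tertiary C23 by the oxygen of the internal epoxide (C22 retained) and the bridged oxonium ion is then opened at C19 with inversion by C14 of the allylsilane through a chair (C15 methyl equatorial, acetoxy axial, vinyl equatorial), so that rings D and C form together, C18/C19/C22 are relayed from the epoxides, C14 is set by the chair and the expelled silyl group regenerates TMSOTf.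

Step 5
Reactants: 7 (3R,5aR,6R,7S,9aR)-6-ethenyl-3-hydroxy-2,2,5a,7-tetramethyldecahydro-1-benzoxepin-7-yl acetate
Product: 8 (3R,5aR,6R,7S,9aR)-6-ethenyl-2,2,5a,7-tetramethyldecahydro-1-benzoxepine-3,7-diyl diacetate
Conditions: Ac2O, pyridine, DMAP (cat.), CH2Cl2, rt
Reagents that add atoms: acetic anhydride, CC(=O)OC(C)=O
Why: DMAP-catalysed acetylation of the hindered secondary C22 alcohol (no stereocentre touched) is done now so that the only hydroxyl set free at the end is the one at C3.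

Step 6
Reactants: 9 geranyl bromide; 10 1-(trimethylsilyl)propyne
Product: 13 (5E)-6,10-dimethylundeca-5,9-dien-1-yne, via silylpropynyllithium 11 (not isolated), via silyl enyne 12 (not isolated)
Conditions: 10, n-BuLi, THF, −78 → −20 °C; then 9, −78 °C → rt; then MeOH, K2CO3, rt
Reagents that add atoms: none
Why: SN2 alkylation of the silyl-blocked propargyl anion at the primary allylic bromide (the silyl group suppresses allenyl products and the E-alkene is untouched) followed by in-situ methanolysis of the alkynylsilane gives the terminal 1,5-enyne with no new stereocentre.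

Step 7
Reactants: 13 (5E)-6,10-dimethylundeca-5,9-dien-1-yne
Product: 15 [(2Z,5E)-2-(iodomethylidene)-6,10-dimethylundeca-5,9-dien-1-yl]trimethylsilane, via alkenylcopper 14 (not isolated)
Conditions: Me3SiCH2MgCl, CuBr·SMe2, Et2O/Me2S, −40 → −10 °C; then I2, THF, −78 → 0 °C
Reagents that add atoms: (trimethylsilyl)methylmagnesium chloride, C[Si](C)(C)C[Mg]Cl; iodine, II
Why: Normant carbocupration adds the organocopper syn across the terminal alkyne with the silylmethyl group on the internal carbon and copper on the terminal carbon, and iodinolysis with retention places iodine cis to CH2SiMe3, the geometry that later puts C12 trans to C9.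

Step 8
Reactants: 15 [(2Z,5E)-2-(iodomethylidene)-6,10-dimethylundeca-5,9-dien-1-yl]trimethylsilane
Product: 16 {(2Z)-4-[(2R,3R)-3-{2-[(2R)-3,3-dimethyloxiran-2-yl]ethyl}-3-methyloxiran-2-yl]-2-(iodomethylidene)butyl}trimethylsilane
Conditions: D-fructose-derived Shi ketone (0.5 equiv), KHSO5 (2.4 equiv, as 2KHSO5·KHSO4·K2SO4), K2CO3, Bu4NHSO4, MeCN/CH2(OMe)2/aq. Na2B4O7–Na2EDTA buffer, −10 °C
Reagents that add atoms: potassium peroxymonosulfate, [K+].[O-]S(=O)(=O)OO
Why: Shi asymmetric epoxidation again gives the (R,R) and (R) epoxides of the two remote trisubstituted alkenes by the same spiro transition state, while the iodine-bearing alkene is deactivated toward the electrophilic dioxirane and survives when the oxidant is limited.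

Step 9
Reactants: 8 (3R,5aR,6R,7S,9aR)-6-ethenyl-2,2,5a,7-tetramethyldecahydro-1-benzoxepine-3,7-diyl diacetate; 16 {(2Z)-4-[(2R,3R)-3-{2-[(2R)-3,3-dimethyloxiran-2-yl]ethyl}-3-methyloxiran-2-yl]-2-(iodomethylidene)butyl}trimethylsilane
Product: 18 (3R,5aR,6R,7S,9aR)-6-{(3Z)-6-[(2R,3R)-3-{2-[(2R)-3,3-dimethyloxiran-2-yl]ethyl}-3-methyloxiran-2-yl]-4-[(trimethylsilyl)methyl]hex-3-en-1-yl}-2,2,5a,7-tetramethyldecahydro-1-benzoxepine-3,7-diyl diacetate, via alkylborane 17 (not isolated)
Conditions: 8, 9-BBN, THF, rt; then 16, PdCl2(dppf) (10 mol %), AsPh3, Cs2CO3, DMF/THF/H2O, rt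
Reagents that add atoms: none
Why: Anti-Markovnikov hydroboration of the vinyl group followed by B-alkyl Suzuki–Miyaura coupling with the alkenyl iodide forms the C11–C12 bond with retention of alkene geometry under conditions that spare epoxides, acetates and the allylsilane, and creates no stereocentre.

Step 10
Reactants: 18 (3R,5aR,6R,7S,9aR)-6-{(3Z)-6-[(2R,3R)-3-{2-[(2R)-3,3-dimethyloxiran-2-yl]ethyl}-3-methyloxiran-2-yl]-4-[(trimethylsilyl)methyl]hex-3-en-1-yl}-2,2,5a,7-tetramethyldecahydro-1-benzoxepine-3,7-diyl diacetate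
Product: 20 (3R,5aR,6R,7S,9aR)-6-{2-[(3R,5aR,6S,9aR)-3-hydroxy-2,2,5a-trimethyl-7-methylidenedecahydro-1-benzoxepin-6-yl]ethyl}-2,2,5a,7-tetramethyldecahydro-1-benzoxepine-3,7-diyl diacetate (CNP0412606.2), via trimethylsilyl ether 19 (not isolated)
Conditions: TMSOTf (0.3 equiv), 2,6-di-tert-butyl-4-methylpyridine (0.5 equiv), CH2Cl2, −78 °C; then 1 M aq. HCl, THF, 0 °C
Reagents that add atoms: none
Why: A second epoxide-opening oxa-/carbacyclisation cascade with allylsilane termination, in which the silylated terminal epoxide is opened at C2 by the internal epoxide oxygen (C3 retained), the bridged oxonium ion is opened at C6 with inversion by C11 through a chair with C12 equatorial (C7 retained, C11 set as S), and the β-silyl cation collapses only to the exocyclic C10 methylene, so that rings A and B form together and the mild acidic work-up frees just the C3 hydroxyl.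

**Compound list**

1 | (3S,6E)-nerolidol | C=C[C@@](C)(O)CC/C=C(\C)CCC=C(C)C | starting material
2 | (3S,6E)-nerolidyl acetate | C=C[C@@](C)(OC(C)=O)CC/C=C(\C)CCC=C(C)C | intermediate
3 | (3S,6R,7R,10R)-6,7:10,11-diepoxy-3,7,11-trimethyldodec-1-en-3-yl acetate | C=C[C@@](C)(OC(C)=O)CC[C@H]1O[C@]1(C)CC[C@H]1OC1(C)C | intermediate
4 | allyltrimethylsilane | C=CC[Si](C)(C)C | starting material
5 | (2E,4S,7R,8R,11R)-7,8:11,12-diepoxy-4,8,12-trimethyl-1-(trimethylsilyl)tridec-2-en-4-yl acetate | C[Si](C)(C)C/C=C/[C@@](C)(OC(C)=O)CC[C@H]1O[C@]1(C)CC[C@H]1OC1(C)C | intermediate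
6 | (3R,5aR,6R,7S,9aR)-6-ethenyl-2,2,5a,7-tetramethyl-3-(trimethylsilyloxy)decahydro-1-benzoxepin-7-yl acetate | C=C[C@@H]1[C@@]2(C)CC[C@@H](O[Si](C)(C)C)C(C)(C)O[C@@H]2CC[C@]1(C)OC(C)=O | intermediate (not isolated)
7 | (3R,5aR,6R,7S,9aR)-6-ethenyl-3-hydroxy-2,2,5a,7-tetramethyldecahydro-1-benzoxepin-7-yl acetate | C=C[C@@H]1[C@@]2(C)CC[C@@H](O)C(C)(C)O[C@@H]2CC[C@]1(C)OC(C)=O | intermediate
8 | (3R,5aR,6R,7S,9aR)-6-ethenyl-2,2,5a,7-tetramethyldecahydro-1-benzoxepine-3,7-diyl diacetate | C=C[C@@H]1[C@@]2(C)CC[C@@H](OC(C)=O)C(C)(C)O[C@@H]2CC[C@]1(C)OC(C)=O | intermediate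
9 | geranyl bromide, (2E)-1-bromo-3,7-dimethylocta-2,6-diene | BrC/C=C(\C)CCC=C(C)C | starting material
10 | 1-(trimethylsilyl)propyne | CC#C[Si](C)(C)C | starting material
11 | [3-(trimethylsilyl)prop-2-yn-1-yl]lithium | [Li]CC#C[Si](C)(C)C | intermediate (not isolated)
12 | trimethyl[(5E)-6,10-dimethylundeca-5,9-dien-1-yn-1-yl]silane | C[Si](C)(C)C#CCC/C=C(\C)CCC=C(C)C | intermediate (not isolated)
13 | (5E)-6,10-dimethylundeca-5,9-dien-1-yne | C#CCC/C=C(\C)CCC=C(C)C | intermediate
14 | [(1Z,5E)-6,10-dimethyl-2-(trimethylsilylmethyl)undeca-1,5,9-trien-1-yl]copper | [Cu]/C=C(\C[Si](C)(C)C)CC/C=C(\C)CCC=C(C)C | intermediate (not isolated)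
15 | [(2Z,5E)-2-(iodomethylidene)-6,10-dimethylundeca-5,9-dien-1-yl]trimethylsilane | I/C=C(\C[Si](C)(C)C)CC/C=C(\C)CCC=C(C)C | intermediate
16 | {(2Z)-4-[(2R,3R)-3-{2-[(2R)-3,3-dimethyloxiran-2-yl]ethyl}-3-methyloxiran-2-yl]-2-(iodomethylidene)butyl}trimethylsilane | I/C=C(\C[Si](C)(C)C)CC[C@H]1O[C@]1(C)CC[C@H]1OC1(C)C | intermediate
17 | 9-{2-[(3R,5aR,6R,7S,9aR)-3,7-diacetoxy-2,2,5a,7-tetramethyldecahydro-1-benzoxepin-6-yl]ethyl}-9-borabicyclo[3.3.1]nonane | B1(CC[C@@H]3[C@@]4(C)CC[C@@H](OC(C)=O)C(C)(C)O[C@@H]4CC[C@]3(C)OC(C)=O)C2CCCC1CCC2 | intermediate (not isolated)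
18 | (3R,5aR,6R,7S,9aR)-6-{(3Z)-6-[(2R,3R)-3-{2-[(2R)-3,3-dimethyloxiran-2-yl]ethyl}-3-methyloxiran-2-yl]-4-[(trimethylsilyl)methyl]hex-3-en-1-yl}-2,2,5a,7-tetramethyldecahydro-1-benzoxepine-3,7-diyl diacetate | C[Si](C)(C)C/C(CC[C@H]1O[C@]1(C)CC[C@H]1OC1(C)C)=C\CC[C@@H]1[C@@]2(C)CC[C@@H](OC(C)=O)C(C)(C)O[C@@H]2CC[C@]1(C)OC(C)=O | intermediate
19 | 3-O-trimethylsilyl ether of 20 (left-half C3) | C=C1CC[C@H]2OC(C)(C)[C@H](O[Si](C)(C)C)CC[C@]2(C)[C@H]1CC[C@@H]1[C@@]2(C)CC[C@@H](OC(C)=O)C(C)(C)O[C@@H]2CC[C@]1(C)OC(C)=O | intermediate (not isolated)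
20 | (3R,5aR,6R,7S,9aR)-6-{2-[(3R,5aR,6S,9aR)-3-hydroxy-2,2,5a-trimethyl-7-methylidenedecahydro-1-benzoxepin-6-yl]ethyl}-2,2,5a,7-tetramethyldecahydro-1-benzoxepine-3,7-diyl diacetate | C=C1CC[C@H]2OC(C)(C)[C@H](O)CC[C@]2(C)[C@H]1CC[C@@H]1[C@@]2(C)CC[C@@H](OC(C)=O)C(C)(C)O[C@@H]2CC[C@]1(C)OC(C)=O | target

**Step count**

Total: 10 steps. Longest linear sequence: 7 steps (1, 2, 3, 4, 5, 9, 10).

**Three steps most likely to fail**

Step 4. The tertiary acetate of 5 is allylic and could ionise under the silyl triflate, and the acetate lowers the nucleophilicity of the allylsilane. The fallback sets out from 1 and comes back at 8; it carries the C15 oxygen through the cascade as a bulky silyl ether and acetylates afterwards. Compound 1 is silylated (TBSOTf, 2,6-lutidine) to the tert-butyldimethylsilyl ether of nerolidol F1. This is epoxidised as in step 2 to the diepoxide F2 and cross-metathesised with 4 as in step 3 to the allylsilane F3. The step 4 cascade without acid work-up gives the bicyclic bis-silyl ether F4, which is desilylated (HF·pyridine, THF) to the vinyl diol F5. Exhaustive acetylation (Ac2O, DMAP, Et3N, 60 °C, or Ac2O with catalytic Bi(OTf)3) then gives 8.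

Step 7. The silylmethylcopper may add sluggishly to a plain 1-alkyne; the same fallback also answers poor chemoselectivity in step 8. It sets out from 13 and comes back at 19, and it gives up the allylsilane terminator. Zirconium-catalysed carboalumination of 13 (Me3Al, Cp2ZrCl2, CH2Cl2) gives the alkenylalane F6, and iodinolysis gives (1E,5E)-1-iodo-2,6,10-trimethylundeca-1,5,9-triene F7. Shi epoxidation as in step 8 gives the diepoxy iodide F8, and Suzuki coupling with 17 as in step 9 gives the methyl-substituted coupled alkene F9. The cascade is then run with TMSOTf (1.1 equiv) and excess 2,6-di-tert-butyl-4-methylpyridine, so that the C10 cation is ended by loss of a methyl proton to the hindered base, giving 19. The exocyclic isomer must be separated from endocyclic isomers on AgNO3-impregnated silica.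

Step 10. The two-ring closure on the fully decorated substrate may suffer from the tertiary acetate or from premature reaction of the very nucleophilic allylsilane. The fallback sets out from 17 and comes back at 20; it uses an enol silane terminator and makes the methylene from a ketone.
- The borane 17 is oxidised (NaBO3·4H2O, THF/H2O) to the primary alcohol F10 and then (Dess–Martin periodinane, NaHCO3) to the aldehyde F11.
- Geranylacetone F12 is epoxidised as in step 2 to the diepoxy ketone F13.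
- The kinetic lithium enolate F14 of F13 (LiN(iPr)2, THF, −78 °C, methyl side) adds to F11 to give the aldol F15.
- The mesylate F16 (MsCl, Et3N) is eliminated with DBU to the (E)-enone F17.
- Conjugate hydrosilylation (Et3SiH, RhCl(PPh3)3 cat.) gives the (Z)-triethylsilyl enol ether F18 with the double bond fixed between C10 and C11.
- The step 10 cascade conditions give the C3-triethylsilyl ether ketone F19, and acidic work-up gives the hydroxy ketone F20; C11 is α to the ketone and settles equatorial.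
- Methylenation without base (Zn, CH2Br2, TiCl4, THF/CH2Cl2) gives 20.

**Further compounds**

F1 | step 4 | tert-butyldimethylsilyl ether of (3S,6E)-nerolidol | C=C[C@@](C)(O[Si](C)(C)C(C)(C)C)CC/C=C(\C)CCC=C(C)C
F2 | step 4 | (3S,6R,7R,10R)-6,7:10,11-diepoxide of F1 | C=C[C@@](C)(O[Si](C)(C)C(C)(C)C)CC[C@H]1O[C@]1(C)CC[C@H]1OC1(C)C
F3 | step 4 | allylsilane from F2 (silyl ether analogue of 5) | C[Si](C)(C)C/C=C/[C@@](C)(O[Si](C)(C)C(C)(C)C)CC[C@H]1O[C@]1(C)CC[C@H]1OC1(C)C
F4 | step 4 | bicyclic bis-silyl ether (C15 O-TBS, C22 O-TMS) | C=C[C@@H]1[C@@]2(C)CC[C@@H](O[Si](C)(C)C)C(C)(C)O[C@@H]2CC[C@]1(C)O[Si](C)(C)C(C)(C)C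
F5 | step 4 | (3R,5aR,6R,7S,9aR)-6-ethenyl-2,2,5a,7-tetramethyldecahydro-1-benzoxepine-3,7-diol | C=C[C@@H]1[C@@]2(C)CC[C@@H](O)C(C)(C)O[C@@H]2CC[C@]1(C)O
F6 | step 7 | dimethyl[(1E,5E)-2,6,10-trimethylundeca-1,5,9-trien-1-yl]alane | C[Al](C)/C=C(\C)CC/C=C(\C)CCC=C(C)C
F7 | step 7 | (1E,5E)-1-iodo-2,6,10-trimethylundeca-1,5,9-triene | I/C=C(\C)CC/C=C(\C)CCC=C(C)C
F8 | step 7 | (R,R),(R)-diepoxide of F7 | I/C=C(\C)CC[C@H]1O[C@]1(C)CC[C@H]1OC1(C)C
F9 | step 7 | coupled diepoxide with C10 methyl in place of CH2SiMe3 (analogue of 18) | C/C(CC[C@H]1O[C@]1(C)CC[C@H]1OC1(C)C)=C\CC[C@@H]1[C@@]2(C)CC[C@@H](OC(C)=O)C(C)(C)O[C@@H]2CC[C@]1(C)OC(C)=O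
F10 | step 10 | primary alcohol from 17 (C12 hydroxyl) | OCC[C@@H]1[C@@]2(C)CC[C@@H](OC(C)=O)C(C)(C)O[C@@H]2CC[C@]1(C)OC(C)=O
F11 | step 10 | C12 aldehyde | O=CC[C@@H]1[C@@]2(C)CC[C@@H](OC(C)=O)C(C)(C)O[C@@H]2CC[C@]1(C)OC(C)=O
F12 | step 10 | geranylacetone, (5E)-6,10-dimethylundeca-5,9-dien-2-one | CC(=O)CC/C=C(\C)CCC=C(C)C
F13 | step 10 | (5R,6R,9R)-5,6:9,10-diepoxy-6,10-dimethylundecan-2-one | CC(=O)CC[C@H]1O[C@]1(C)CC[C@H]1OC1(C)C
F14 | step 10 | kinetic lithium enolate of F13 | C=C(O[Li])CC[C@H]1O[C@]1(C)CC[C@H]1OC1(C)C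
F15 | step 10 | aldol adduct (C12 carbinol, epimer mixture) | O=C(CC[C@H]1O[C@]1(C)CC[C@H]1OC1(C)C)CC(O)C[C@@H]1[C@@]2(C)CC[C@@H](OC(C)=O)C(C)(C)O[C@@H]2CC[C@]1(C)OC(C)=O
F16 | step 10 | mesylate of F15 | O=C(CC[C@H]1O[C@]1(C)CC[C@H]1OC1(C)C)CC(OS(C)(=O)=O)C[C@@H]1[C@@]2(C)CC[C@@H](OC(C)=O)C(C)(C)O[C@@H]2CC[C@]1(C)OC(C)=O
F17 | step 10 | (E)-enone (C11=C12, C10 ketone) | O=C(CC[C@H]1O[C@]1(C)CC[C@H]1OC1(C)C)/C=C/C[C@@H]1[C@@]2(C)CC[C@@H](OC(C)=O)C(C)(C)O[C@@H]2CC[C@]1(C)OC(C)=O
F18 | step 10 | (Z)-triethylsilyl enol ether (C10=C11) | CC[Si](CC)(CC)O/C(CC[C@H]1O[C@]1(C)CC[C@H]1OC1(C)C)=C\CC[C@@H]1[C@@]2(C)CC[C@@H](OC(C)=O)C(C)(C)O[C@@H]2CC[C@]1(C)OC(C)=O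
F19 | step 10 | C10 ketone with C3 triethylsilyl ether | O=C1CC[C@H]2OC(C)(C)[C@H](O[Si](CC)(CC)CC)CC[C@]2(C)[C@H]1CC[C@@H]1[C@@]2(C)CC[C@@H](OC(C)=O)C(C)(C)O[C@@H]2CC[C@]1(C)OC(C)=O
F20 | step 10 | C10 ketone with free C3 hydroxyl | O=C1CC[C@H]2OC(C)(C)[C@H](O)CC[C@]2(C)[C@H]1CC[C@@H]1[C@@]2(C)CC[C@@H](OC(C)=O)C(C)(C)O[C@@H]2CC[C@]1(C)OC(C)=O
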